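Z, one hand of the racemate, was 50.0% of the charge, and G comes from it, so I took that share as the ceiling of G. This was my assumption, because Q was never read. I called the ceiling minus G the gap. The larch run, this very flask followed so far, showed the gap shrinking from 30 percentage points at 10.0 s to 1.9 points at 40.0 s, so it halved about every 7.55 s: the gap half-life, an apparent half-life read with the scatter of the readings.

| flask | Z | Q | J | remark | time |
|---|---|---|---|---|---|
| larch | 0.10 M | 0.10 M | 18 mM (held) | the very flask that is asked about, followed so far |  |
| flask | 0.10 M | 0.10 M | 18 mM (held) |  | 2.0 min |

larch run (percent of the Z and Q together charged)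

| time / s | G / % | Z / % |
|---|---|---|
| 10.0 | 20.1 | 26.5 |
| 15.0 | 28.5 | 15.9 |
| 20.0 | 35.4 | 8.4 |
| 30.0 | 43.8 | 1.9 |
| 40.0 | 48.1 | 0 |

(standard deviation of a reading: 0.5 percentage points)

- how much G there is at 2.0 min, in percent of the Z and Q together charged
- the change that raises the amount of G at 2.0 min, in percent of the Z and Q together charged most ("none" if none brings more than 2 percentage points) (ochre / teal / none)
- amount of G at 2.0 min, in percent of the Z and Q together charged, after teal

- ochre: doubling the saturation concentration of J, all else as stated
- teal: doubling the transfer coefficient of J, all else as stated

- D is single-handed; Z and Q are mirror images of each other, charged as a racemate, each of them at the stated concentration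
- the numbers in the tables scatter by 0.5 percentage points (one standard deviation)
- at the start none of J is in solution
- the handed part of D does not stay in what it makes, so the products of the two hands are mirror images too

I then turned the question round. For ochre or teal to gain more than 2 points under an unmoved ceiling, the gap had to exceed that at 2.0 min, and from its value at 10.0 s this needed a half-life of 28.2 s. The larch readings gave less than that, and the opening stretch up to 15.0 s, at 10.5 s, gave less as well. From 40.0 s to 2.0 min lay 10.6 half-lives, for which I reckoned a gap of 0.0012 points, far less than the mark. So I committed to the ceiling for G, with and without teal, and to no useful change.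

The forecast gave 50%, none and 50%, holding that “the plateau is set by the Z charge”. The flask gave 50.0%, none and 50.0%; ochre added 0 points and teal added 0 points.

    Z ⇌ Q (k = 0.0133 /s)
    J ⇌ D, rate k2*(csat - [D]) (kL = 0.468 /s)
    G ⇌ L (k = 0.103 /s)
    D + Z → G (k = 33.3 /M/s)
    D + Q → L (k = 11.5 /M/s)

G lay at the ceiling at 2.00 min, beside L at 50.0%. I next took the gap half-life to the neighbouring flask, stopped at 30 s, where it reckoned a gap of 4.8 points. That flask held G at 44.0%, a gap of 6 points, more than reckoned and more than the mark. In it, 2.3% of the charged Z and 18% of the charged Q remained.

Readings and results were computed for an exercise; noise was put on by code.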